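Petrosin A is a meso, head-to-tail dimer: two enantiomeric 3-methylquinolizidin-2-ones (ring A carries the C2 ketone, ring B carries C9) are tied into a 16-membered ring by two five-carbon chains, each running from C9 of one half to C1 of the other. Cutting each chain at the bond next to C9 leaves a single racemic monomer with a branched, hindered vinyl group on C9 and an unhindered pent-4-enyl group on C1. Because the hindered vinyl group hardly homodimerizes, ruthenium-catalysed olefin metathesis of the N-protonated monomer should join vinyl to pentenyl twice, making both chain bonds and the macrocycle in one operation. Hydrogenation then gives the target.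

Key step: step 8

Remark: petrosin A is meso, so all chiral intermediates are racemic; a SMILES without a tag at the methyl-bearing carbon means the racemate, the two monomer enantiomers are numbered separately, and a species differing from a numbered compound only by proton transfer or by a metal on O, N or acetylide carbon before aqueous quench is treated as that compound (quinolizidine numbering: N5, bridgehead C9a).

Step 1
Reactants: 1 5-chloropent-1-yne; 2 (iodomethyl)trimethylsilane
Product: 3 (6-chlorohex-2-yn-1-yl)trimethylsilane
Conditions: n-BuLi, THF, −78 → 0 °C; then 2, THF, reflux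
Reagents that add atoms: none
Why: Acetylide alkylation (SN2): the lithium acetylide of 1 displaces iodide from the primary α-silyl iodide 2, a far better electrophile than the chain chloride, which is therefore kept for step 6; no stereocentre is formed.

Step 2
Reactants: 3 (6-chlorohex-2-yn-1-yl)trimethylsilane
Product: 4 [(2Z)-6-chlorohex-2-en-1-yl]trimethylsilane
Conditions: H2 (1 atm), Pd/CaCO3 poisoned with Pb(OAc)2 (Lindlar catalyst), quinoline, hexane, rt
Reagents that add atoms: none
Why: Lindlar semihydrogenation: syn delivery of hydrogen on the poisoned palladium surface gives the (Z)-alkene and stops there, leaving the C–Cl and C–Si bonds untouched.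

Step 3
Reactants: 5 (±)-3-[(tert-butoxycarbonyl)amino]-2-methylpropanoic acid
Product: 7 tert-butyl N-{3-[methoxy(methyl)amino]-2-methyl-3-oxopropyl}carbamate (Weinreb amide), via acyl imidazolide 6 (not isolated)
Conditions: CDI, CH2Cl2, 0 °C → rt; then MeNHOMe·HCl, rt; aq NaHCO3
Reagents that add atoms: N,O-dimethylhydroxylamine hydrochloride, CNOC.Cl
Why: Amide coupling through the acyl imidazolide (CDI activation) gives the Weinreb amide; the carbamate and the racemic α-methyl centre are spectators.

Step 4
Reactants: 7 Weinreb amide; 8 6-bromohex-1-ene
Product: 10 tert-butyl N-(2-methyl-3-oxonon-8-en-1-yl)carbamate, via hex-5-enylmagnesium bromide 9 (not isolated)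
Conditions: 8, Mg, THF, rt; then 7, THF, 0 °C → rt (2.5 equiv of 9); 1 M HCl, 0 °C
Reagents that add atoms: none
Why: Weinreb ketone synthesis: after the first equivalent of Grignard reagent has deprotonated the carbamate N–H, addition to the N-methoxy-N-methylamide gives a magnesium-chelated tetrahedral adduct that collapses to the ketone only on acidic quench, so no tertiary alcohol forms.

Step 5
Reactants: 10 tert-butyl N-(2-methyl-3-oxonon-8-en-1-yl)carbamate
Product: 13 3-methyl-5-(pent-4-en-1-yl)-2,3-dihydropyridin-4(1H)-one, via Boc enaminone 11 (not isolated), via amino enaminone 12 (not isolated)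
Conditions: t-BuOCH(NMe2)2, PhMe, 100 °C; concentrate; TFA, CH2Cl2, 0 °C → rt; concentrate; K2CO3, MeOH, rt
Reagents that add atoms: tert-butoxybis(dimethylamino)methane (Bredereck's reagent), CN(C)C(OC(C)(C)C)N(C)C
Why: Enaminone formation then transamination: the formamide aminal condenses at the only methylene α to the ketone (the α-methine cannot give an enaminone), and after acidolysis of the Boc group the free amine adds to the enaminone β-carbon and expels dimethylamine (6-endo-trig addition–elimination) to give the cyclic vinylogous amide; C3 stays racemic.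

Step 6
Reactants: 13 3-methyl-5-(pent-4-en-1-yl)-2,3-dihydropyridin-4(1H)-one; 4 [(2Z)-6-chlorohex-2-en-1-yl]trimethylsilane
Product: 14 3-methyl-5-(pent-4-en-1-yl)-1-[(4Z)-6-(trimethylsilyl)hex-4-en-1-yl]-2,3-dihydropyridin-4(1H)-one
Conditions: NaH, DMF, 0 °C; then 4, NaI (cat.), 60 °C
Reagents that add atoms: none
Why: N-alkylation of the sodium salt of the vinylogous amide (SN2, with in situ Finkelstein exchange to the iodide), attack through nitrogen rather than oxygen being usual for 2,3-dihydro-4-pyridone anions with soft primary halides; the allylsilane, which would not survive the acid of step 5, is inert to NaH.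

Step 7
Reactants: 14 N-alkylated dihydropyridone
Product: 15 (1R,3R,9R,9aS)-9-ethenyl-3-methyl-1-(pent-4-en-1-yl)octahydro-2H-quinolizin-2-one and 16, its (1S,3S,9S,9aR) enantiomer, formed together as the racemate
Conditions: TiCl4 (2 equiv), CH2Cl2, −78 → −20 °C; aq NaHCO3; then K2CO3, MeOH, rt
Reagents that add atoms: none
Why: Intramolecular Hosomi–Sakurai conjugate addition: TiCl4 on the carbonyl oxygen turns the vinylogous amide into an unsaturated iminium ion that the allylsilane attacks at C9a through a chair-like 6-exo-trig transition state (anti SE2', loss of Me3SiCl) with the (Z)-alkenyl group pseudo-equatorial, which should set H-9 and H-9a trans, while C1 and C3, both α to the ketone, are then settled by K2CO3/MeOH equilibration in the arrangement that avoids the peri (syn-pentane) clash between equatorial groups on C1 and C9, that is axial pentenyl on C1 and equatorial methyl on C3.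

Step 8
Reactants: 15 (1R,3R,9R,9aS)-monomer; 16 (1S,3S,9S,9aR)-monomer (one equivalent each, as the racemate)
Product: 18 (E,E)-tetradehydropetrosin A, via linear head-to-tail dimer 17 (not isolated)
Conditions: TsOH·H2O (1.05 equiv per N), CH2Cl2, rt; then second-generation Grubbs catalyst RuCl2(=CHPh)(H2IMes)(PCy3) (2 × 5 mol %), CH2Cl2 (0.01 M), 40 °C, Ar sparge; aq NaHCO3; chromatography
Reagents that add atoms: none
Why: Olefin metathesis through metallacyclobutanes: the ruthenium alkylidene loads on the unhindered pent-4-enyl terminus and undergoes [2+2]/retro-[2+2] with the C9 vinyl group of a second monomer, ethylene being expelled. The closest known reaction type is head-to-tail cross-metathesis cyclodimerization of a diene that carries one fast-homodimerizing and one allylically branched terminal olefin, which gives macrocyclic dienes. The 16-membered ring is closed by the second event, an intramolecular ring-closing metathesis between the remaining C9 vinyl and C1 pent-4-enyl ends of 17. No stereocentre is formed; the (E) geometry of both new alkenes is the one expected for an unstrained 16-membered ring and is erased in step 9. Head-to-tail selectivity is needed and is secured by the branching at C9 (ring B), which makes vinyl–vinyl coupling slow while the pentenyl–pentenyl homodimer stays a reactive internal olefin that re-enters the reversible manifold; N-protonation keeps both amines off ruthenium, and moderate dilution with ethylene removal should let the strained eight-membered ring that one monomer can close by itself reopen and funnel to the cyclic dimer. Unlike and like enantiomers pair without preference, so meso 18 is separated from the homochiral dimer by chromatography.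

Step 9
Reactants: 18 (E,E)-tetradehydropetrosin A
Product: 19 petrosin A
Conditions: H2 (1 atm), Pd/C (10% palladium on carbon), MeOH, rt; filter; K2CO3, MeOH, rt
Reagents that add atoms: none
Why: Heterogeneous catalytic hydrogenation saturates the two disubstituted chain alkenes without touching the ketones or tertiary amines and creates no stereocentre; the brief K2CO3/MeOH treatment should return C1 and C3 to their thermodynamic configuration if they drifted in the acidic metathesis medium.

Compound list
1 | 5-chloropent-1-yne | ClCCCC#C | starting material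
2 | (iodomethyl)trimethylsilane | C[Si](C)(C)CI | starting material
3 | (6-chlorohex-2-yn-1-yl)trimethylsilane | ClCCCC#CC[Si](C)(C)C | intermediate
4 | [(2Z)-6-chlorohex-2-en-1-yl]trimethylsilane | ClCCC/C=C\C[Si](C)(C)C | intermediate
5 | (±)-3-[(tert-butoxycarbonyl)amino]-2-methylpropanoic acid | CC(CNC(=O)OC(C)(C)C)C(=O)O | starting material
6 | acyl imidazolide, tert-butyl N-[3-(1H-imidazol-1-yl)-2-methyl-3-oxopropyl]carbamate | CC(CNC(=O)OC(C)(C)C)C(=O)n1ccnc1 | intermediate
7 | Weinreb amide, tert-butyl N-{3-[methoxy(methyl)amino]-2-methyl-3-oxopropyl}carbamate | CC(CNC(=O)OC(C)(C)C)C(=O)N(C)OC | intermediate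
8 | 6-bromohex-1-ene | C=CCCCCBr | starting material
9 | hex-5-enylmagnesium bromide | C=CCCCC[Mg]Br | intermediate
10 | tert-butyl N-(2-methyl-3-oxonon-8-en-1-yl)carbamate | CC(CNC(=O)OC(C)(C)C)C(=O)CCCCC=C | intermediate
11 | Boc enaminone, tert-butyl N-{(4E)-4-[(dimethylamino)methylidene]-2-methyl-3-oxonon-8-en-1-yl}carbamate | CC(CNC(=O)OC(C)(C)C)C(=O)/C(CCCC=C)=C/N(C)C | intermediate
12 | amino enaminone, (4E)-1-amino-4-[(dimethylamino)methylidene]-2-methylnon-8-en-3-one | CC(CN)C(=O)/C(CCCC=C)=C/N(C)C | intermediate
13 | 3-methyl-5-(pent-4-en-1-yl)-2,3-dihydropyridin-4(1H)-one | CC1CNC=C(CCCC=C)C1=O | intermediate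
14 | 3-methyl-5-(pent-4-en-1-yl)-1-[(4Z)-6-(trimethylsilyl)hex-4-en-1-yl]-2,3-dihydropyridin-4(1H)-one | CC1CN(CCC/C=C\C[Si](C)(C)C)C=C(CCCC=C)C1=O | intermediate
15 | (1R,3R,9R,9aS)-9-ethenyl-3-methyl-1-(pent-4-en-1-yl)octahydro-2H-quinolizin-2-one | C[C@@H]1CN2CCC[C@H](C=C)[C@H]2[C@@H](CCCC=C)C1=O | intermediate
16 | (1S,3S,9S,9aR)-9-ethenyl-3-methyl-1-(pent-4-en-1-yl)octahydro-2H-quinolizin-2-one | C[C@H]1CN2CCC[C@@H](C=C)[C@@H]2[C@H](CCCC=C)C1=O | intermediate
17 | linear head-to-tail dimer: C9 of the 15-configured unit joined through (E)-CH=CH(CH2)3 to C1 of the 16-configured unit; one free pent-4-enyl group and one free vinyl group | C[C@@H]1CN2CCC[C@H](/C=C/CCC[C@@H]3C(=O)[C@@H](C)CN4CCC[C@@H](C=C)[C@H]34)[C@H]2[C@@H](CCCC=C)C1=O | intermediate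
18 | (E,E)-tetradehydropetrosin A: meso 16-membered cyclic dimer, C9 of each unit joined to C1 of the other by an (E)-CH=CH(CH2)3 chain with the alkene next to C9 | C[C@@H]1CN2CCC[C@@H]3/C=C/CCC[C@@H]4C(=O)[C@@H](C)CN5CCC[C@@H](/C=C/CCC[C@@H](C1=O)[C@H]32)[C@H]45 | intermediate
19 | petrosin A | C[C@@H]1CN2CCC[C@@H]3CCCCC[C@@H]4C(=O)[C@@H](C)CN5CCC[C@@H](CCCCC[C@@H](C1=O)[C@H]32)[C@H]45 | target

Total step count: 9. Longest linear sequence: 7 steps (steps 3 to 9, from 5 to 19).

Steps most likely to fail

Step 8. What may go wrong: ring closure within one monomer (its own C9 vinyl group onto its own C1 pentenyl group, giving an eight-membered cycloalkene) may outrun the pairing of two monomers, and turnover at the hindered vinyl group may be slow. The fallback sets out from 15 and 16 and comes back at 18, and it uses this ring closure instead of fighting it. Each monomer is closed on purpose at high dilution (same catalyst and TsOH, about 1 mM) to the tricyclic (Z)-cyclooctene F1 from 15 and the enantiomeric (Z)-cyclooctene F2 from 16. These are isolated and exposed as the concentrated racemate (about 0.3 M) to strain-driven ring-opening metathesis, then diluted to about 10 mM so that the oligomers back-bite to the 16-membered diene. This is ring-opening cyclodimerization of a cyclooctene to a cyclohexadeca-1,9-diene, a known process, and it needs no removal of ethylene. The head-to-head alternative would have to form a doubly branched C9–CH=CH–C9 alkene and should stay minor. 18 is again separated from the homochiral dimer.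

Step 7. What may go wrong: protodesilylation of the allylsilane before the C–C bond forms, or closure through the chair with the alkenyl group axial, which would give the cis H-9/H-9a relationship. The fallback sets out from 13 and comes back at 15 and 16, closing ring B at N5–C6 instead of C9–C9a. 13 is N-acylated (Boc2O, DMAP, MeCN) to the vinylogous imide tert-butyl 3-methyl-4-oxo-5-(pent-4-en-1-yl)-2,3-dihydropyridine-1(4H)-carboxylate F3, a much stronger acceptor. Intermolecular Lewis-acid conjugate allylation with 4 (TiCl4, CH2Cl2, −78 °C) should give tert-butyl 2-(6-chlorohex-1-en-3-yl)-5-methyl-4-oxo-3-(pent-4-en-1-yl)piperidine-1-carboxylate F4, whose C9/C9a diastereomers can be separated at this open-chain stage. TFA removes the Boc group to give the amino chloride 2-(6-chlorohex-1-en-3-yl)-5-methyl-3-(pent-4-en-1-yl)piperidin-4-one F5. K2CO3 and NaI in MeCN at 60 °C then close ring B by intramolecular N-alkylation (6-exo-tet) and equilibrate C1 and C3, giving 15 and 16.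

Step 5. What may go wrong: sluggish or incomplete aminomethylenation at the hindered methylene, with β-elimination of the carbamate on prolonged heating. The fallback sets out from 7 and comes back at 13, building the ring before the C5 substituent. Ethynylmagnesium bromide adds to 7 to give the ynone tert-butyl N-(2-methyl-3-oxopent-4-yn-1-yl)carbamate F6. HCl in dioxane followed by K2CO3 in MeOH removes the Boc group and closes the ring by 6-endo-dig aza-Michael addition to 3-methyl-2,3-dihydropyridin-4(1H)-one F7. N-Iodosuccinimide iodinates the nucleophilic C5 to give 5-iodo-3-methyl-2,3-dihydropyridin-4(1H)-one F8. Suzuki–Miyaura coupling with potassium pent-4-enyltrifluoroborate (Pd(OAc)2, RuPhos, K2CO3, toluene–water, 80 °C) then gives 13.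

Further compounds
F1 | step 8 | tricyclic (Z)-cyclooctene from 15 (C9 and C1 bridged by CH=CH(CH2)3, configuration of 15 retained) | C[C@@H]1CN2CCC[C@@H]3/C=C\CCC[C@@H](C1=O)[C@H]32
F2 | step 8 | enantiomeric (Z)-cyclooctene from 16 | C[C@H]1CN2CCC[C@H]3/C=C\CCC[C@H](C1=O)[C@@H]32
F3 | step 7 | tert-butyl 3-methyl-4-oxo-5-(pent-4-en-1-yl)-2,3-dihydropyridine-1(4H)-carboxylate (racemic) | CC1CN(C(=O)OC(C)(C)C)C=C(CCCC=C)C1=O
F4 | step 7 | tert-butyl 2-(6-chlorohex-1-en-3-yl)-5-methyl-4-oxo-3-(pent-4-en-1-yl)piperidine-1-carboxylate (racemic, enantiomer leading to 15 drawn) | C[C@@H]1CN(C(=O)OC(C)(C)C)[C@@H]([C@@H](C=C)CCCCl)[C@@H](CCCC=C)C1=O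
F5 | step 7 | 2-(6-chlorohex-1-en-3-yl)-5-methyl-3-(pent-4-en-1-yl)piperidin-4-one (racemic, enantiomer leading to 15 drawn) | C[C@@H]1CN[C@@H]([C@@H](C=C)CCCCl)[C@@H](CCCC=C)C1=O
F6 | step 5 | tert-butyl N-(2-methyl-3-oxopent-4-yn-1-yl)carbamate (racemic) | CC(CNC(=O)OC(C)(C)C)C(=O)C#C
F7 | step 5 | 3-methyl-2,3-dihydropyridin-4(1H)-one (racemic) | CC1CNC=CC1=O
F8 | step 5 | 5-iodo-3-methyl-2,3-dihydropyridin-4(1H)-one (racemic) | CC1CNC=C(I)C1=O
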